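**Retrosynthetic overview**
- Last bond: benzylic C1 to the phloroglucinol ring, by acid-triggered Friedel–Crafts addition of the dihydrochalcone (Hoesch product of phloroglucinol and 3-(4-methoxyphenyl)propanenitrile) to the para-quinone methide of a 1,4-bis(4-hydroxyphenyl)-2,3-dimethylbutan-1-ol; C1 is set by 1,2-induction from C2.
- The carbinol comes from an aryl ketone, made by aryl Grignard addition to a Weinreb amide derived from an N-acyl oxazolidinone.
- Key disconnection: C2–C3 of the butane chain, by oxidative cross-coupling of two enolates (Evans propionimide and 4'-benzyloxypropiophenone), in which one α-carbon reacts with reversed polarity to give a 1,4-dicarbonyl; the auxiliary sets C2, and the extra ketone is then erased to CH2.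
- Rings: none is built; all four benzene rings are bought and the oxazolidinone is a bought, recoverable auxiliary.

Assumption: the target is the (1R,2S,3R) isomer encoded by the SMILES; the 0.5 M THF solution of [4-(oxan-2-yloxy)phenyl]magnesium bromide is used as bought.

**Route**

Step 1
Reactants: 1 (4R)-4-benzyl-3-propanoyl-1,3-oxazolidin-2-one; 2 1-[4-(benzyloxy)phenyl]propan-1-one
Product: 5 (4R)-4-benzyl-3-[(2S,3S)-4-[4-(benzyloxy)phenyl]-2,3-dimethyl-4-oxobutanoyl]-1,3-oxazolidin-2-one, via imide lithium enolate 3 (not isolated), via ketone lithium enolate 4 (not isolated)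
Conditions: 1 (1.0 equiv), 2 (1.5 equiv), LiN(iPr)2 (2.6 equiv), THF, −78 °C, 30 min; then Fe(acac)3 (2.2 equiv), −78 °C → rt
Reagents that add atoms: none
Why: Oxidative enolate heterocoupling, in which one-electron oxidation of the mixed lithium enolates by trivalent iron turns one α-carbon into an electrophilic α-carbonyl radical (an enolonium equivalent) that is trapped by the other enolate, so two normally nucleophilic α-carbons are joined; the chelated Z-enolate 3 reacts on the face away from the benzyl group of the (R)-auxiliary, which sets C2 as S, while C3 next to the ketone forms with low selectivity of unpredictable sense (about 2:1 expected) and the (2S,3S) isomer is separated by chromatography.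

Step 2
Reactants: 5 (4R)-4-benzyl-3-[(2S,3S)-4-[4-(benzyloxy)phenyl]-2,3-dimethyl-4-oxobutanoyl]-1,3-oxazolidin-2-one
Product: 8 (4R)-4-benzyl-3-[(2S,3R)-4-(4-hydroxyphenyl)-2,3-dimethylbutanoyl]-1,3-oxazolidin-2-one, via phenol ketone 6 (not isolated), via benzylic carbinol 7 (not isolated)
Conditions: H2 (4 atm), 10% Pd/C, EtOAc–AcOH 4:1, rt
Reagents that add atoms: none
Why: Catalytic hydrogenolysis, in which the benzyl ether is cleaved first, the electron-rich aryl ketone is hydrogenated to the carbinol and its para-hydroxybenzylic C–O bond is then cleaved to CH2, with no bond to C2 or C3 broken (C3 changes descriptor from S to R only because the CIP priorities change).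

Step 3
Reactants: 8 (4R)-4-benzyl-3-[(2S,3R)-4-(4-hydroxyphenyl)-2,3-dimethylbutanoyl]-1,3-oxazolidin-2-one
Product: 9 (2S,3R)-4-(4-hydroxyphenyl)-N-methoxy-N,2,3-trimethylbutanamide
Conditions: MeNHOMe·HCl (4 equiv), AlMe3 (4 equiv), CH2Cl2, −10 °C → rt; 1 M HCl work-up
Reagents that add atoms: N,O-dimethylhydroxylamine hydrochloride, CNOC.Cl
Why: Weinreb amidation, in which the aluminium amide attacks the exocyclic carbonyl of the N-acyl oxazolidinone and releases the recoverable auxiliary without touching the α-stereocentre.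

Step 4
Reactants: 9 (2S,3R)-4-(4-hydroxyphenyl)-N-methoxy-N,2,3-trimethylbutanamide
Product: 12 (2S,3R)-1,4-bis(4-hydroxyphenyl)-2,3-dimethylbutan-1-one, via magnesium hemiaminal 10 (not isolated), via oxanyl ether ketone 11 (not isolated)
Conditions: 4-(THPO)C6H4MgBr (3.5 equiv, 0.5 M in THF), THF, 0 °C → rt; then 1 M HCl, THF, rt, 30 min
Reagents that add atoms: [4-(oxan-2-yloxy)phenyl]magnesium bromide, Br[Mg]c1ccc(OC2CCCCO2)cc1
Why: Weinreb ketone synthesis, in which the aryl Grignard adds only once because the chelated hemiaminal 10 survives until the acidic quench, which also hydrolyses the oxanyl acetal to the free phenol (the first equivalent of Grignard is consumed by the phenol proton of 9).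

Step 5
Reactants: 13 benzene-1,3,5-triol (phloroglucinol); 14 3-(4-methoxyphenyl)propanenitrile
Product: 16 3-(4-methoxyphenyl)-1-(2,4,6-trihydroxyphenyl)propan-1-one, via ketiminium chloride 15 (not isolated)
Conditions: HCl (g), ZnCl2 (0.3 equiv), Et2O, 0 °C, 24 h; then H2O, 100 °C, 2 h
Reagents that add atoms: water, O
Why: Hoesch reaction (Friedel–Crafts-type C-acylation of the symmetrical triphenol by the activated nitrile), which stops at mono-acylation because the ketiminium salt precipitates and deactivates the ring.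

Step 6
Reactants: 12 (2S,3R)-1,4-bis(4-hydroxyphenyl)-2,3-dimethylbutan-1-one; 16 3-(4-methoxyphenyl)-1-(2,4,6-trihydroxyphenyl)propan-1-one
Product: 19 1-{3-[(1R,2S,3R)-1,4-bis(4-hydroxyphenyl)-2,3-dimethylbutyl]-2,4,6-trihydroxyphenyl}-3-(4-methoxyphenyl)propan-1-one, via benzylic alcohol 17 (not isolated), via para-quinone methide 18 (not isolated)
Conditions: NaBH4 (3 equiv), CeCl3·7H2O (1.2 equiv), MeOH, −40 → 0 °C; then 16 (4 equiv), HCl in MeOH (to 0.2 M), −20 → 0 °C
Reagents that add atoms: none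
Why: Luche reduction followed by acid-triggered Friedel–Crafts alkylation (1,6-addition of the phloroglucinol ring to para-quinone methide 18), in which the two free ring positions of 16 are equivalent and the new C1 centre is set by 1,2-induction from C2 (allylic-strain-controlled conformer with the C2–H in the plane of the cation, arene attack anti to the larger C3 branch), predicted to give the 1R epimer as the major one, which is separated from the minor 1S epimer by chromatography.

**Compound list**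

1 | (4R)-4-benzyl-3-propanoyl-1,3-oxazolidin-2-one | CCC(=O)N1[C@H](Cc2ccccc2)COC1=O | starting material
2 | 1-[4-(benzyloxy)phenyl]propan-1-one | CCC(=O)c1ccc(OCc2ccccc2)cc1 | starting material
3 | lithium (Z)-enolate of 1 | C/C=C(\O[Li])N1[C@H](Cc2ccccc2)COC1=O | intermediate
4 | lithium (Z)-enolate of 2 | C/C=C(\O[Li])c1ccc(OCc2ccccc2)cc1 | intermediate
5 | (4R)-4-benzyl-3-[(2S,3S)-4-[4-(benzyloxy)phenyl]-2,3-dimethyl-4-oxobutanoyl]-1,3-oxazolidin-2-one | O=C(c1ccc(OCc2ccccc2)cc1)[C@@H](C)[C@H](C)C(=O)N1[C@H](Cc2ccccc2)COC1=O | intermediate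
6 | (4R)-4-benzyl-3-[(2S,3S)-4-(4-hydroxyphenyl)-2,3-dimethyl-4-oxobutanoyl]-1,3-oxazolidin-2-one | O=C(c1ccc(O)cc1)[C@@H](C)[C@H](C)C(=O)N1[C@H](Cc2ccccc2)COC1=O | intermediate
7 | (4R)-4-benzyl-3-[(2S,3S)-4-hydroxy-4-(4-hydroxyphenyl)-2,3-dimethylbutanoyl]-1,3-oxazolidin-2-one (both C4 epimers) | OC(c1ccc(O)cc1)[C@@H](C)[C@H](C)C(=O)N1[C@H](Cc2ccccc2)COC1=O | intermediate
8 | (4R)-4-benzyl-3-[(2S,3R)-4-(4-hydroxyphenyl)-2,3-dimethylbutanoyl]-1,3-oxazolidin-2-one | Oc1ccc(C[C@@H](C)[C@H](C)C(=O)N2[C@H](Cc3ccccc3)COC2=O)cc1 | intermediate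
9 | (2S,3R)-4-(4-hydroxyphenyl)-N-methoxy-N,2,3-trimethylbutanamide | CON(C)C(=O)[C@@H](C)[C@H](C)Cc1ccc(O)cc1 | intermediate
10 | bromomagnesium hemiaminal alkoxide from 9 and the Grignard reagent (phenol as its bromomagnesium salt) | CON(C)C(O[Mg]Br)(c1ccc(OC2CCCCO2)cc1)[C@@H](C)[C@H](C)Cc1ccc(O[Mg]Br)cc1 | intermediate
11 | (2S,3R)-4-(4-hydroxyphenyl)-2,3-dimethyl-1-[4-(oxan-2-yloxy)phenyl]butan-1-one | O=C(c1ccc(OC2CCCCO2)cc1)[C@@H](C)[C@H](C)Cc1ccc(O)cc1 | intermediate
12 | (2S,3R)-1,4-bis(4-hydroxyphenyl)-2,3-dimethylbutan-1-one | O=C(c1ccc(O)cc1)[C@@H](C)[C@H](C)Cc1ccc(O)cc1 | intermediate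
13 | benzene-1,3,5-triol (phloroglucinol) | Oc1cc(O)cc(O)c1 | starting material
14 | 3-(4-methoxyphenyl)propanenitrile | COc1ccc(CCC#N)cc1 | starting material
15 | 3-(4-methoxyphenyl)-1-(2,4,6-trihydroxyphenyl)propan-1-iminium chloride | COc1ccc(CCC(=[NH2+])c2c(O)cc(O)cc2O)cc1.[Cl-] | intermediate
16 | 3-(4-methoxyphenyl)-1-(2,4,6-trihydroxyphenyl)propan-1-one | COc1ccc(CCC(=O)c2c(O)cc(O)cc2O)cc1 | intermediate
17 | (2S,3R)-1,4-bis(4-hydroxyphenyl)-2,3-dimethylbutan-1-ol (both C1 epimers) | OC(c1ccc(O)cc1)[C@@H](C)[C@H](C)Cc1ccc(O)cc1 | intermediate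
18 | 4-[(2S,3R)-4-(4-hydroxyphenyl)-2,3-dimethylbutylidene]cyclohexa-2,5-dien-1-one | O=C1C=CC(=C[C@@H](C)[C@H](C)Cc2ccc(O)cc2)C=C1 | intermediate
19 | 1-{3-[(1R,2S,3R)-1,4-bis(4-hydroxyphenyl)-2,3-dimethylbutyl]-2,4,6-trihydroxyphenyl}-3-(4-methoxyphenyl)propan-1-one | COc1ccc(CCC(=O)c2c(O)cc(O)c([C@@H](c3ccc(O)cc3)[C@@H](C)[C@H](C)Cc3ccc(O)cc3)c2O)cc1 | target

**Step count**
Total: 6 steps. Longest linear sequence: 5 steps (1, 2, 3, 4, 6); step 5 is the one-step side branch.

**Three steps most likely to fail, with fallbacks**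

Step 1 (heterocoupling). Homodimers lower the yield, and above all C3 next to the ketone is formed with little control, so a large part of the coupled material may be the wrong C3 epimer. The fallback sets out from 1 and comes back at 5, fixing both centres by a polar enolonium route. Benzyl (S)-lactate is converted (Tf2O, 2,6-lutidine, CH2Cl2, −78 °C) into benzyl (2S)-2-{[(trifluoromethyl)sulfonyl]oxy}propanoate F1. The sodium enolate of 1 (NaN(SiMe3)2, THF, −78 °C) displaces the triflate of this enolonium equivalent with inversion to give benzyl (2S,3S)-4-[(4R)-4-benzyl-2-oxo-1,3-oxazolidin-3-yl]-2,3-dimethyl-4-oxobutanoate F2, where the imide α-carbon is set by the auxiliary and the ester α-carbon by the lactate. Hydrogenolysis (H2, Pd/C, EtOAc) gives (2S,3S)-4-[(4R)-4-benzyl-2-oxo-1,3-oxazolidin-3-yl]-2,3-dimethyl-4-oxobutanoic acid F3. Para-selective Friedel–Crafts acylation of benzyl phenyl ether with the mixed trifluoroacetic anhydride of F3 ((CF3CO)2O, cat. H3PO4, CH2Cl2, 0 °C → rt) then delivers 5.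

Step 6 (reduction and Friedel–Crafts union). The 1R/1S ratio rests on acyclic 1,2-induction and may be only moderate; double alkylation of 16 and the protic one-pot medium are further risks. The fallback sets out from 12 and comes back at 19, changing the order of bond formation. Ketone 12 is reduced as before, but carbinol 17 is isolated and alkylated with phloroglucinol 13 (10 equiv, cat. TsOH, MeCN, −30 °C) to give 2-[(1R,2S,3R)-1,4-bis(4-hydroxyphenyl)-2,3-dimethylbutyl]benzene-1,3,5-triol F4, whose C1 epimers are separated at this stage. The acyl chain is then put on last by a Hoesch reaction with 14 (HCl, ZnCl2, Et2O–dioxane, 0 °C; then H2O, 60 °C), which runs through 1-{3-[(1R,2S,3R)-1,4-bis(4-hydroxyphenyl)-2,3-dimethylbutyl]-2,4,6-trihydroxyphenyl}-3-(4-methoxyphenyl)propan-1-iminium chloride F5 to 19; the two free ring positions of F4 are equivalent.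

Step 2 (hydrogenolysis). Carbinol 7 can lactonise onto the imide and expel the auxiliary before its C–O bond is cleaved, and the acidic medium may epimerise C3 while the ketone is still present. The fallback sets out from 5 and comes back at 9, using the lactonisation on purpose. The ketone of 5 is reduced (NaBH4, MeOH, −20 °C) and the γ-hydroxy imide closes, with loss of the auxiliary, to the trans lactone (3S,4S,5RS)-5-[4-(benzyloxy)phenyl]-3,4-dimethyloxolan-2-one F6. Hydrogenolysis (H2, Pd/C, AcOH) cleaves both the benzyl ether and the benzylic lactone C–O bond to give (2S,3R)-4-(4-hydroxyphenyl)-2,3-dimethylbutanoic acid F7. Coupling with MeNHOMe·HCl (EDC·HCl, HOBt, iPr2NEt, CH2Cl2) re-enters the route at 9.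

**Further compounds**

F1 | step 1 | benzyl (2S)-2-{[(trifluoromethyl)sulfonyl]oxy}propanoate | C[C@H](OS(=O)(=O)C(F)(F)F)C(=O)OCc1ccccc1
F2 | step 1 | benzyl (2S,3S)-4-[(4R)-4-benzyl-2-oxo-1,3-oxazolidin-3-yl]-2,3-dimethyl-4-oxobutanoate | O=C(OCc1ccccc1)[C@@H](C)[C@H](C)C(=O)N1[C@H](Cc2ccccc2)COC1=O
F3 | step 1 | (2S,3S)-4-[(4R)-4-benzyl-2-oxo-1,3-oxazolidin-3-yl]-2,3-dimethyl-4-oxobutanoic acid | O=C(O)[C@@H](C)[C@H](C)C(=O)N1[C@H](Cc2ccccc2)COC1=O
F4 | step 6 | 2-[(1R,2S,3R)-1,4-bis(4-hydroxyphenyl)-2,3-dimethylbutyl]benzene-1,3,5-triol | Oc1cc(O)c([C@@H](c2ccc(O)cc2)[C@@H](C)[C@H](C)Cc2ccc(O)cc2)c(O)c1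
F5 | step 6 | 1-{3-[(1R,2S,3R)-1,4-bis(4-hydroxyphenyl)-2,3-dimethylbutyl]-2,4,6-trihydroxyphenyl}-3-(4-methoxyphenyl)propan-1-iminium chloride | COc1ccc(CCC(=[NH2+])c2c(O)cc(O)c([C@@H](c3ccc(O)cc3)[C@@H](C)[C@H](C)Cc3ccc(O)cc3)c2O)cc1.[Cl-]
F6 | step 2 | (3S,4S,5RS)-5-[4-(benzyloxy)phenyl]-3,4-dimethyloxolan-2-one | O=C1OC(c2ccc(OCc3ccccc3)cc2)[C@@H](C)[C@@H]1C
F7 | step 2 | (2S,3R)-4-(4-hydroxyphenyl)-2,3-dimethylbutanoic acid | OC(=O)[C@@H](C)[C@H](C)Cc1ccc(O)cc1
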